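# Kaempferol 7-O-sulfate (11): synthesis proposal

## The problem

Compound 11 is a flat, achiral 2-aryl-3-hydroxy-4H-chromen-4-one. Ring A (C4a–C8a) is fused to the pyranone ring C (O1, C2, C3, C4) and ring B hangs on C2, so there is no stereocentre to set and none that could control another. The skeleton is the small part of the task. The large part is that four hydroxyl oxygens (O3, O5, O7, O4') sit on one conjugated system and only O7 may carry the SO3H group. O7–H and O4'–H are both vinylogous acids of the C4 carbonyl (through ring A, and through ring B and C2=C3), so they differ little towards SO3 donors; the enolic O3–H reacts as well, and only O5–H is taken out of play by its hydrogen bond to O=C4. The aryl hydrogen sulfate will not survive rough treatment: it solvolyses in acid and on heating and makes every later intermediate ionic, so it must come late and be followed only by neutral, non-hydrolytic chemistry, which excludes methyl ethers, acetals and Lewis acids on the other oxygens. C3 carries an oxygen α to the ketone, a 1,2-dioxygen pattern that is usually added by a separate oxidation unless it is already present in a building block. The feature that opens the plan is ring A: O1, O5 and O7 stand on the alternate carbons C8a, C5 and C7, and C4a, C6 and C8 carry C4 or hydrogen, so ring A is phloroglucinol 4, whose three oxygens and three C–H carbons are equivalent by symmetry until the C4–C3–C2 bridge is attached. Attaching that bridge to unprotected 4 therefore cannot give regioisomers, and the closure of ring C itself sorts three identical OH groups into an ether (O1), a chelated, inert phenol (O5) and one free, acidic phenol (O7). O3 and O4' belong to the bridge and to ring B and can be bought already masked as benzyl ethers, which hydrogenolysis removes without touching an aryl sulfate.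

## Retrosynthesis

**11 ⇒ 10.** The cut is the acidic O–H of the sulfate, exchanged for a Bu3NH+ counter-ion. The free acid catalyses its own solvolysis, so it should exist only after the last operation. Carrying the acid through any earlier step would expose O7–S to protons for longer. Salt 10 is no simpler in skeleton, but it is stable and soluble in organic solvents. The forward step must exchange the cation in the cold and must not concentrate an acidic solution by heat.

**10 ⇒ 9.** The cuts are O3–CH2Ph and O4'–CH2Ph.
- Benzyl is preferred to acyl, which would scramble onto the ring A hydroxyls in the hot key step.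
- It is preferred to methyl, which needs Lewis acids that also cleave O–S.
- It is preferred to acetals, which need aqueous acid.

The precursor 9 is lipophilic and can be chromatographed. The forward reaction must cleave two benzyl ethers without reducing C2=C3 and without breaking O7–S.

**9 ⇒ 8.** The cut is O7–S. In 8 the choice among the oxygens is made by structure, not by reagent control: O3 and O4' are ethers, O1 is in the ring, O5–H is chelated, and O7–H is the only hydroxyl left. The precursor is neutral and free of sulfur. The forward reaction is a plain phenol sulfation that only has to leave the chelated O5–H alone.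

**8 ⇒ 3 + 4 (key).** The cuts are C4–C4a and O1–C2, the two bonds that tie the three-carbon bridge to ring A.
- The neighbouring pairs of cuts are C2–C3 with O1–C2, or C3–O with O1–C2. Both lead back to an acylphloroglucinol whose three hydroxyls are already inequivalent and would need individual protection.
- Cutting both ring A bonds leads back to symmetric, unprotected 4.
- A tricycle with four differentiated oxygens becomes a C6 triol and the acyclic β-keto ester 3.
- The forward reaction, which runs through ketene 5, ester 6 and triketone 7, must end in C-acylation rather than O-acylation. It must close on the aroyl ketone (chromone) and not on the ester carbonyl (coumarin). It must stop after one annulation, and it must be free of acid so that the benzyl ethers survive.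

**3 ⇒ 1 + 2.** The cut is the bond that becomes C2–C3. This places the dissonant oxygen O3 in commercial glycolate 1, so no oxidation step is needed. Both benzyl groups arrive with purchased reagents, so no protection step is spent. The forward reaction is a crossed Claisen condensation between an enolisable ester and a non-enolisable aroyl chloride.

## Roads not taken

**Alternative 1:** This is the most obvious road. Only O7–S is cut and the synthesis starts from commercial kaempferol A1. The forward key step is site-selective sulfation of A1. It can be run directly with one equivalent of an SO3 complex, or after peracetylation to tetraacetate A2 and nucleophilic removal of the most activated ester to give the 3,5,4'-triacetate A3 with O7–H free.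
- In A1, O7–H and O4'–H are conjugated to the same carbonyl and O3–H is also reactive, so the direct reaction depends on small rate differences and gives ionic regioisomers that are hard to separate.
- The acetate detour replaces one kinetic selection by another (one of four esters) and risks acyl migration onto the freed O7.
- The chosen plan never has to choose among hydroxyls of a flavonol, uses no selective protection or deprotection, and builds the skeleton from bulk chemicals in the same number of steps.

**Alternative 2:** O1–C2 and C3–O are cut. The forward key step is the Algar–Flynn–Oyamada oxidative cyclisation of the 2'-hydroxychalcone A4 with alkaline H2O2 to give flavonol A5.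
- Ring A must first be split into three differently treated oxygens (free at 2', benzyl at 6', a temporary group at 4') by stepwise protection of an acylphloroglucinol. That is the same discrimination problem, only moved forward.
- The 6'-substituent twists the aroyl group and favours 5-exo attack at Cα, the aurone channel.
- O3 emerges free and needs its own benzylation, and the temporary group on O7 has to be removed with acid before sulfation.
- The route is about twice as long, and its key step solves neither the O7 problem nor the O3 problem.

**Alternative 3:** C7–O is cut. The forward key step is iridium-catalysed C–H borylation of the 7-deoxyflavonol tris(silyl ether) A6 at C7, the only C–H flanked by two C–H carbons. This gives boronate A7, and oxidation then gives a 7-OH that is born free.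
- The idea puts O7 in last, but it discards an oxygen that 4 supplies for nothing.
- It forbids benzyl ethers, because their phenyl rings offer open C–H sites.
- C8–H is shielded only by the tied-back ring oxygen O1.
- A classical flavonol synthesis of the 7-deoxy core from a 2,6-dioxygenated acetophenone is still needed.
- The precursor of this key step is hardly simpler than its product, whereas 3 and 4 are far simpler than 8.

Key step: step 2

Assumption: 11 has no stereocentre and no stereogenic double bond, so the request for a single enantiomer has no object; the sulfate is taken as the free hydrogen sulfate drawn and is made from its stable Bu3NH+ salt 10 only in the last step.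

## Route

Step 1
Reactants: 1 ethyl 2-(benzyloxy)acetate; 2 4-(benzyloxy)benzoyl chloride
Product: 3 ethyl 2-(benzyloxy)-3-[4-(benzyloxy)phenyl]-3-oxopropanoate (racemic)
Conditions: LiHMDS (2.1 equiv), THF, −78 °C; then 2, −78 → −20 °C; aq NH4Cl
Reagents that add atoms: none
Why: Crossed Claisen condensation (C-acylation of a lithium glycolate enolate by a non-enolisable aroyl chloride); the second equivalent of base turns 3 at once into its chelated enolate, which stops double acylation, and the low temperature keeps the benzyloxy enolate from Wittig rearrangement. The new C–H centre is racemic and enolisable and disappears in step 2.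

Step 2
Reactants: 3 ethyl 2-(benzyloxy)-3-[4-(benzyloxy)phenyl]-3-oxopropanoate; 4 phloroglucinol (anhydrous)
Product: 8 3,4'-di-O-benzylkaempferol (3-benzyloxy-2-[4-(benzyloxy)phenyl]-5,7-dihydroxy-4H-chromen-4-one), via α-oxoketene 5 (not isolated), via phloroglucinyl ester 6 (not isolated), via C-acyl triketone 7 (not isolated)
Conditions: 4 (2 equiv), neat melt, Ar sweep, 235–240 °C (microwave or metal bath), 10–20 min, EtOH and H2O distilled off; excess 4 removed with water
Reagents that add atoms: none
Why: Mentzer pyrone synthesis (uncatalysed thermal condensation of a phenol with a β-keto ester), run here as an annulative desymmetrisation of 4. The enol of 3 loses ethanol in a six-centre retro-ene process to give α-oxoketene 5, whose ketene carbon (the future C4) is by far the strongest electrophile present and is captured by an OH of 4 to give aryl ester 6. At this temperature O-acylation is reversible (6 ⇌ 5 + 4), whereas attack of an ortho ring carbon of the very nucleophilic phloroglucinol nucleus on C4 (thermal Fries-type transfer) is not, because triketone 7 is held by two O–H···O=C4 hydrogen bonds. Ring C then closes by 6-exo-trig addition of one flanking OH (the future O1) to the aroyl carbonyl carbon C2 and loss of water, driven by formation of the aromatic 4-pyranone. No stereocentre is formed: the labile C3–H centre of 3, 6 and 7 becomes sp2. Site selectivity is not needed, since the three C–H carbons of 4 and the two OH groups next to each are equivalent and all six modes of attachment give the same 8. Chromone rather than coumarin (Pechmann) closure is secured by the absence of acid and by the 4-benzyloxy donor, which makes the aroyl ketone a poor electrophile for a ring carbon, and a second annulation is held back because C4=O deactivates ring A of 8. The step leaves O3 and O4' benzylated, O1 in the ring, O5–H chelated and O7–H as the only reactive hydroxyl.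

Step 3
Reactants: 8 3,4'-di-O-benzylkaempferol
Product: 9 tributylammonium 3,4'-di-O-benzylkaempferol 7-sulfate
Conditions: Bu3N·SO3 (1.5 equiv), MeCN–DMF, 50 °C
Reagents that add atoms: tributylsulfoammonium betaine (Bu3N·SO3), CCCC[N+](CCCC)(CCCC)S(=O)(=O)[O-]
Why: O-sulfation of a phenol by an amine–SO3 complex; O7–H is the only hydroxyl available, because O5–H is locked in a six-membered hydrogen bond to O=C4 and is less acidic and less nucleophilic, and O3 and O4' are ethers. The lipophilic Bu3NH+ counter-ion keeps 9 soluble in organic solvents, so it can be purified on amine-buffered silica.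

Step 4
Reactants: 9 tributylammonium 3,4'-di-O-benzylkaempferol 7-sulfate
Product: 10 tributylammonium kaempferol 7-sulfate
Conditions: H2 (1 atm), Pd(OH)2/C, MeOH–THF, rt
Reagents that add atoms: none
Why: Catalytic hydrogenolysis of an aryl and an enol benzyl ether; salts of aryl sulfate monoesters are inert to H2/Pd, the tetrasubstituted cross-conjugated C2=C3 bond is not reduced at 1 atm, and the reaction forms no acid. The fully protonated ammonium ion of a strong acid releases no free amine that could slow the catalyst.

Step 5
Reactants: 10 tributylammonium kaempferol 7-sulfate
Product: 11 kaempferol 7-O-sulfate (free hydrogen sulfate)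
Conditions: Dowex 50WX8 (H+ form) column, MeOH–H2O, 0 °C; immediate freeze-drying
Reagents that add atoms: none
Why: Cation exchange on a sulfonic acid resin in column mode replaces Bu3NH+ by H+ by mass action. Cold elution and freeze-drying avoid warm concentrated acid, the condition under which O7–S solvolyses.

## Compound list

1 | ethyl 2-(benzyloxy)acetate | CCOC(=O)COCc1ccccc1 | starting material
2 | 4-(benzyloxy)benzoyl chloride | O=C(Cl)c1ccc(OCc2ccccc2)cc1 | starting material
3 | ethyl 2-(benzyloxy)-3-[4-(benzyloxy)phenyl]-3-oxopropanoate (racemic, enolisable) | CCOC(=O)C(OCc1ccccc1)C(=O)c1ccc(OCc2ccccc2)cc1 | intermediate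
4 | phloroglucinol (benzene-1,3,5-triol) | Oc1cc(O)cc(O)c1 | starting material
5 | 2-(benzyloxy)-3-[4-(benzyloxy)phenyl]-3-oxoprop-1-en-1-one (α-oxoketene) | O=C=C(OCc1ccccc1)C(=O)c1ccc(OCc2ccccc2)cc1 | intermediate
6 | 3,5-dihydroxyphenyl 2-(benzyloxy)-3-[4-(benzyloxy)phenyl]-3-oxopropanoate (racemic) | Oc1cc(O)cc(OC(=O)C(OCc2ccccc2)C(=O)c2ccc(OCc3ccccc3)cc2)c1 | intermediate
7 | 2-(benzyloxy)-1-[4-(benzyloxy)phenyl]-3-(2,4,6-trihydroxyphenyl)propane-1,3-dione (racemic) | O=C(c1ccc(OCc2ccccc2)cc1)C(OCc1ccccc1)C(=O)c1c(O)cc(O)cc1O | intermediate
8 | 3,4'-di-O-benzylkaempferol | O=c1c(OCc2ccccc2)c(-c2ccc(OCc3ccccc3)cc2)oc2cc(O)cc(O)c12 | intermediate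
9 | tributylammonium 3,4'-di-O-benzylkaempferol 7-sulfate | CCCC[NH+](CCCC)CCCC.O=c1c(OCc2ccccc2)c(-c2ccc(OCc3ccccc3)cc2)oc2cc(OS(=O)(=O)[O-])cc(O)c12 | intermediate
10 | tributylammonium kaempferol 7-sulfate | CCCC[NH+](CCCC)CCCC.O=c1c(O)c(-c2ccc(O)cc2)oc2cc(OS(=O)(=O)[O-])cc(O)c12 | intermediate
11 | kaempferol 7-O-sulfate | O=c1c(O)c(-c2ccc(O)cc2)oc2cc(OS(=O)(=O)O)cc(O)c12 | target

## Step count and risks

Total step count: 5. Longest linear sequence: 5 (1 → 3 → 8 → 9 → 10 → 11).

**Risk at step 2 (key step).** Four processes are the most likely failures.
- The water released on ring closure can add to the ketene, which is followed by decarboxylation and drains 3.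
- Closure can take place through the ester carbonyl after attack of a ring carbon on the aroyl ketone (Pechmann mode).
- The O3 benzyl group can be lost or can migrate thermally in the hot phenolic melt.
- The reaction can stall at the O-acyl stage if the temperature is lowered to spare the benzyl groups.

The fallback gives up the one-step union and attaches the bridge in two pieces; it sets out from 4 and comes back at 8. Houben–Hoesch acylation of 4 with benzyloxyacetonitrile (HCl gas, ZnCl2, Et2O, 0 °C) should give the ketiminium chloride F1, which hot water hydrolyses to 2-(benzyloxy)-1-(2,4,6-trihydroxyphenyl)ethanone F2. Exhaustive O-aroylation with 2 in pyridine gives the triester F3. Baker–Venkataraman acyl transfer and cyclodehydration in one flask (KOH, pyridine, 50 °C; then AcOH, cat. H2SO4) give the 5,7-di-O-aroylflavone F4. Methanolysis of its two aryl esters (K2CO3, MeOH–THF) returns 8. Symmetry still removes any regiochemical question, because the two ortho hydroxyls of F2 are equivalent.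

**Risk at step 1.** O-acylation or double acylation of the enolate, self-condensation of 1, and Wittig rearrangement of the benzyloxy enolate on warming are the likely losses, because glycolate enolates are both basic and thermally fragile. The fallback introduces O3 by carbene insertion instead of enolate acylation; it sets out from 2 and comes back at 3. Magnesium-mediated acylation of potassium ethyl malonate with 2 (MgCl2, Et3N, MeCN) and decarboxylation give ethyl 3-[4-(benzyloxy)phenyl]-3-oxopropanoate F5. Diazo transfer (4-acetamidobenzenesulfonyl azide, Et3N) gives the 2-diazo ester F6. Rh2(OAc)4-catalysed O–H insertion into benzyl alcohol gives 3.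

**Risk at step 3.** The conversion of the sparingly soluble 8 may be incomplete, a second sulfation at O5 may set in if the reaction is forced, and the sulfate may be lost on acidic silica during purification of the salt. The fallback carries the sulfate as a neutral diester; it sets out from 8 and comes back at 11. 2,2,2-Trichloroethyl chlorosulfate (Et3N, DMAP, THF, 0 °C) should give the mixed sulfate diester F7, which can be purified by ordinary chromatography. Transfer hydrogenation (Pd/C, HCO2NH4, MeOH) removes the trichloroethyl group and both benzyl ethers in one operation to give ammonium kaempferol 7-sulfate F8. Cation exchange as in step 5 gives 11.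

**Risk at step 5.** Acid-catalysed solvolysis of the O7–S bond may occur while the free acid is eluted and concentrated, because the product is itself a strong acid and C7–O is the oxygen of a vinylogous acid. The fallback makes a salt the isolated and stored form and liberates the acid stoichiometrically; it sets out from 10 and comes back at 11. Metathesis with potassium acetate in MeOH precipitates potassium kaempferol 7-sulfate F9, which is purified by size exclusion or reversed phase. Compound 11 is then set free only when needed, with one equivalent of cold dilute HCl, desalting on a reversed-phase cartridge and freeze-drying.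

## Further compounds

F1 | step 2 | 2-(benzyloxy)-1-(2,4,6-trihydroxyphenyl)ethan-1-iminium chloride | [Cl-].[NH2+]=C(COCc1ccccc1)c1c(O)cc(O)cc1O
F2 | step 2 | 2-(benzyloxy)-1-(2,4,6-trihydroxyphenyl)ethanone | O=C(COCc1ccccc1)c1c(O)cc(O)cc1O
F3 | step 2 | 2-[(benzyloxy)acetyl]benzene-1,3,5-triyl tris[4-(benzyloxy)benzoate] | O=C(COCc1ccccc1)c1c(OC(=O)c2ccc(OCc3ccccc3)cc2)cc(OC(=O)c2ccc(OCc3ccccc3)cc2)cc1OC(=O)c1ccc(OCc2ccccc2)cc1
F4 | step 2 | 3,4'-di-O-benzylkaempferol 5,7-bis[4-(benzyloxy)benzoate] | O=c1c(OCc2ccccc2)c(-c2ccc(OCc3ccccc3)cc2)oc2cc(OC(=O)c3ccc(OCc4ccccc4)cc3)cc(OC(=O)c3ccc(OCc4ccccc4)cc3)c12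
F5 | step 1 | ethyl 3-[4-(benzyloxy)phenyl]-3-oxopropanoate | CCOC(=O)CC(=O)c1ccc(OCc2ccccc2)cc1
F6 | step 1 | ethyl 3-[4-(benzyloxy)phenyl]-2-diazo-3-oxopropanoate | CCOC(=O)C(=[N+]=[N-])C(=O)c1ccc(OCc2ccccc2)cc1
F7 | step 3 | 3,4'-di-O-benzylkaempferol 7-(2,2,2-trichloroethyl sulfate) | O=c1c(OCc2ccccc2)c(-c2ccc(OCc3ccccc3)cc2)oc2cc(OS(=O)(=O)OCC(Cl)(Cl)Cl)cc(O)c12
F8 | step 3 | ammonium kaempferol 7-sulfate | [NH4+].O=c1c(O)c(-c2ccc(O)cc2)oc2cc(OS(=O)(=O)[O-])cc(O)c12
F9 | step 5 | potassium kaempferol 7-sulfate | [K+].O=c1c(O)c(-c2ccc(O)cc2)oc2cc(OS(=O)(=O)[O-])cc(O)c12
A1 | alternative 1 | kaempferol | O=c1c(O)c(-c2ccc(O)cc2)oc2cc(O)cc(O)c12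
A2 | alternative 1 | kaempferol 3,5,7,4'-tetraacetate | CC(=O)Oc1ccc(cc1)-c1oc2cc(OC(C)=O)cc(OC(C)=O)c2c(=O)c1OC(C)=O
A3 | alternative 1 | kaempferol 3,5,4'-triacetate | CC(=O)Oc1ccc(cc1)-c1oc2cc(O)cc(OC(C)=O)c2c(=O)c1OC(C)=O
A4 | alternative 2 | (E)-1-[2-(benzyloxy)-6-hydroxy-4-(methoxymethoxy)phenyl]-3-[4-(benzyloxy)phenyl]prop-2-en-1-one | COCOc1cc(O)c(C(=O)/C=C/c2ccc(OCc3ccccc3)cc2)c(OCc2ccccc2)c1
A5 | alternative 2 | 5-(benzyloxy)-2-[4-(benzyloxy)phenyl]-3-hydroxy-7-(methoxymethoxy)-4H-chromen-4-one | COCOc1cc(OCc2ccccc2)c2c(=O)c(O)c(-c3ccc(OCc4ccccc4)cc3)oc2c1
A6 | alternative 3 | 3,5-bis(tert-butyldimethylsilyloxy)-2-[4-(tert-butyldimethylsilyloxy)phenyl]-4H-chromen-4-one | CC(C)(C)[Si](C)(C)Oc1ccc(cc1)-c1oc2cccc(O[Si](C)(C)C(C)(C)C)c2c(=O)c1O[Si](C)(C)C(C)(C)C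
A7 | alternative 3 | 7-(4,4,5,5-tetramethyl-1,3,2-dioxaborolan-2-yl) derivative of A6 | CC(C)(C)[Si](C)(C)Oc1ccc(cc1)-c1oc2cc(B3OC(C)(C)C(C)(C)O3)cc(O[Si](C)(C)C(C)(C)C)c2c(=O)c1O[Si](C)(C)C(C)(C)C
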